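Readings and results stem from a simulated flask from invented constants.

Slowness was what I saw first in the teal run, which is this flask followed so far: after 40.0 h it still held 22.0% of the two substrates, and the asked time is 5.0 d.

| flask | left-handed substrate | right-handed substrate | partner | free catalyst | precatalyst | remark | time |
|---|---|---|---|---|---|---|---|
| teal | 0.072 M | 0.072 M | 0.216 M | 0.11 mM | 7.2 mM | the very flask that is asked about, followed so far |  |
| grey | 0.072 M | 0.072 M | 0.11 M | 0.11 mM | 7.2 mM | run made earlier |  |
| flask | 0.072 M | 0.072 M | 0.216 M | 0.11 mM | 7.2 mM |  | 5.0 d |

| run | time / h | left-handed substrate / % | right-handed substrate / % | left-handed product / % |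
|---|---|---|---|---|
| teal | 5.00 | 33 | 39 | 23 |
| teal | 10.0 | 27 | 26 | 41 |
| teal | 15.0 | 20 | 21 | 50 |
| teal | 20.0 | 18 | 19 | 56 |
| teal | 25.0 | 17 | 12 | 62 |
| teal | 30.0 | 12 | 11 | 67 |
| teal | 40.0 | 13 | 9 | 73 |
| grey | 4.00 | 42 | 49 | 13 |
| grey | 6.00 | 37 | 44 | 18 |
| grey | 8.00 | 40 | 46 | 22 |
| grey | 15.0 | 32 | 33 | 29 |
| grey | 20.0 | 30 | 31 | 38 |
| grey | 30.0 | 25 | 26 | 40 |
| grey | 50.0 | 26 | 24 | 56 |

(scatter of a reading: 2 percentage points)

- free catalyst is single-handed; left-handed substrate and right-handed substrate are mirror images of each other, charged as a racemate, each of them at the stated concentration
- the numbers in the tables scatter with a standard deviation of 2 percentage points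
- an excess is the difference of the two amounts in percent of their sum
- an excess is below zero if the other one leads

- part of the left-handed substrate and right-handed substrate charged together that has reacted at 5.0 d
- excess of left-handed product over right-handed product in the product at 5.0 d
- excess of right-handed substrate over left-handed substrate among what is left of the two at 5.0 d

A single-handed catalyst couples each mirror-image substrate with its own rate constant. In the teal flask the two substrates fell side by side, 12% and 11% at 30.0 h. Yet left-handed product read 73% at 40.0 h, more than the half of the charge that was left-handed, so right-handed substrate must have been turning into left-handed.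

While the two substrates stand equal, the two couplings run in the ratio of their rate constants, the selectivity factor, and that ratio doesn't change with time. So I reckoned the small product as a correction to the large one. Right-handed product wasn't read, so I took it to be the gap in the balance of the teal run. From 25.0 h on the gap averaged 8.00%, out of readings that each scatter by 2 percentage points, beside a mean left-handed product of 67.3%. That gives the leak share, the part of all product that is right-handed: 10.6%, a value read from these scattered readings. The product excess is then one minus twice that share, and I committed to 78.8%, with a substrate excess near zero.

The forecast gave 93% reacted, a product excess of 80% and a substrate excess of 0%, on the ground that “the substrate is racemising quickly compared with coupling”.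

The flask gave 97.7% reacted, a product excess of 76.1% and a substrate excess of 1.05%, by this scheme:

    partner + free catalyst + left-handed substrate → free catalyst + left-handed product (k = 5630 /M²/h)
    partner + free catalyst + right-handed substrate → free catalyst + right-handed product (k = 715 /M²/h)
    left-handed substrate + racemization catalyst ⇌ right-handed substrate + racemization catalyst, rate k3*[racemization catalyst]*[left-handed substrate] forward; the back reaction follows from the equilibrium constant (k = 382 /M/h)
    partner + racemization catalyst → spent catalyst (k = 0.162 /M/h)
    partner + precatalyst → racemization catalyst + spent reagent (k = 0.228 /M/h)

The product excess already stood at 75.3% at 0.500 d. The leak share of the reacted part gives 10.4% right-handed product, and this flask held 11.7%. A neighbour flask, charged like this one but with 4.4 × 10⁻⁵ M of free catalyst, reacted 85.8%, for which the leak share gives 9.09%; that neighbour held 9.87%.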